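Readings and results were generated by integration for an exercise, and the scatter is random.

Late in the closed runs Jy falls away: Qa makes it from Ym, then turns it into Lx.

| flask | Ym | Qa | remark | time |
|---|---|---|---|---|
| delta | 26 mM | 6.5 µM | run made earlier |  |
| alpha | 17 mM | 6.5 µM | run made earlier |  |
| theta | 39 mM | 6.5 µM | run made earlier |  |
| spring | 26 mM | 6.5 µM | one stirred flow tank at steady state, fed with the mixture as stated, mean residence time 3.0 h |  |
| dusk | 26 mM (fed, over 3.00 h) | 6.5 µM | a stirred flask in which Ym is dosed at a steady rate over 3.00 h without added volume, worked up at 3.0 h | 3.0 h |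
| summer | 26 mM | 6.5 µM | a closed flask charged with all of it at once and left for 3.0 h | 3.0 h |
| winter | 26 mM | 6.5 µM | a tube with plug flow, the mixed feed as stated, residence time 3.0 h | 3.0 h |

| run | time / h | Jy / % |
|---|---|---|
| delta | 0.250 | 30 |
| delta | 0.833 | 73 |
| delta | 1.33 | 67 |
| delta | 2.00 | 52 |
| delta | 3.00 | 36 |
| alpha | 0.500 | 69 |
| alpha | 1.00 | 71 |
| alpha | 1.33 | 62 |
| alpha | 2.00 | 48 |
| alpha | 2.50 | 35 |
| theta | 0.500 | 27 |
| theta | 1.00 | 64 |
| theta | 1.33 | 67 |
| theta | 2.00 | 59 |
| theta | 2.50 | 48 |

(each reading ± 2 percentage points)

- the stated concentrations are those of everything mixed, before any reaction; amounts are the same in each set-up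
- steps thought possible: Ym + Qa -> Jy + Qa; Qa + Jy -> Qa + Lx
- the feed brings no volume worth counting
- the earlier runs were made in a closed, stirred flask

* the set-up with the highest amount of Jy at the outlet or at the end, in percent of the Ym put in ("none" if the first two lie within 2 percentage points) (spring / dusk / summer / winter / none)
* amount of Jy at the outlet or at the end, in percent of the Ym put in, spring
* amount of Jy at the outlet or at the end, in percent of the Ym put in, dusk
* amount of Jy at the outlet or at the end, in percent of the Ym put in, summer
* amount of Jy at the outlet or at the end, in percent of the Ym put in, winter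

I take logarithms of the late readings. Delta loses 0.372 h⁻¹ between 1.33 h and 3.00 h, and alpha loses 0.489 h⁻¹ between 1.33 h and 2.50 h. I leave out theta, whose highest reading comes at 1.33 h. The mean of these two readings is the fading constant 0.430 h⁻¹, the logarithm of Jy lost per hour at this Qa (a pseudo-first-order constant).

My view is that Jy fades for as long as it waits, and that the wait differs from vessel to vessel. In dusk, Ym arrives at 8.67 mM h⁻¹, slower than the 31.2 mM h⁻¹ of Jy formed up to delta's first reading. So I let each portion become Jy as it arrives and fade for the time that remains. Averaged over an even dose, the kept share is (1 − exp(−k·T))/(k·T), with k the fading constant and T the dosing time, which gives 56.2% for dusk. For spring, the tank's spread of waits gives 1/(1 + k·T), or 43.6%.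

My colleague's view is that time counts, not the vessel. Delta had the same Ym, the same Qa and the same flask as summer, so she takes its last reading, 36%, for spring, dusk, summer and winter alike.

The forecast stands on my side, though its numbers are its own: dusk best, with 43% for spring, 55% for dusk, 36% for summer and 36% for winter. In its words: “Dosing wins because Jy is formed late.”

The flasks give 40.1% for spring, 53.3% for dusk, 32.5% for summer and 32.5% for winter, so dusk comes first.

    Ym + Qa → Jy + Qa, rate k1*[Ym]*[Qa]/(1 + ([Ym]/Km1) + ([Ym]/Ksi1)^2) (0.0630 M, 15.6 mM, k = 209 M⁻¹ s⁻¹)
    Qa + Jy → Qa + Lx (k = 18.9 M⁻¹ s⁻¹)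

My colleague's view holds between summer and winter, and at 30.0 h, when dusk and winter both hold 0% Jy. The kept share for dusk stands 2.9 percentage points above the Jy found in dusk, and dusk still holds 7.11% as Ym at 3.00 h. With Qa raised to 0.011 mM in a flask otherwise like dusk, the fading constant taken in proportion to Qa is 0.728 h⁻¹, the kept share is 40.6%, and that flask holds 39.3% as Jy.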